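## Structural features

The target is a cis-fused octahydronaphthalene; locants follow naphthalene numbering throughout. Ring A (C1–C2–C3–C4–C4a–C8a) is a cyclohexene with a C3=C4 double bond and a methyl group on C3. Ring B (C4a–C5–C6–C7–C8–C8a) is saturated. There are six stereocentres: C1 (S), C2 (R), C4a (S), C7 (S), C8 (R) and C8a (R). C2–C1–C8a–C8–C7 form an unbroken row, and C4a flanks C8a. The (2E,4E)-pentadienoic acid on C1, the (E)-but-2-en-2-yl group on C2, the methyl group on C8 and the sulfate oxygen on C7 all lie on the face that carries H4a and H8a. The fragile groups are the secondary alkyl hydrogen sulfate (solvolysis, elimination, strongly acidic when free), the dienoic acid (conjugate addition, E/Z drift) and the doubly allylic C2–H between two trisubstituted alkenes. These exclude late hydrogenation, strong acid and hot strong base. The real difficulty is the crowded C2/C1/C8a/C8 sequence with the cis ring fusion and the C8 methyl group syn to H8a, together with C2, whose configuration must be set independently of ring B. The key step uses the fact that the carboxyl-level carbon on C1, then C1, C8a, C8 and the oxygenated C7 form a 1,5-dioxygenated chain. The C1–C8a bond is therefore the retron of a conjugate addition of a C1 malonate to a ring-B cyclohex-2-enone (C7=O, C8=C8a), and the C8 methyl group sits on the α-carbon of the enolate which that addition leaves behind.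

## Logic of the disconnections

**29 to 28 to 27.** The O–S bond of the sulfate and the ethyl ester are handled last. The sulfate half-ester is the most labile and most polar group, so every earlier intermediate stays neutral and easy to purify. The demand is that sulfation meets a single free hydroxyl (C7), that hydroxide removes the ethyl ester without touching the sulfate monoanion, and that the final acidification is short and cold.

**27 to 25 and 26.** The C=C bond between the exocyclic carbon on C1 and the rest of the dienoate is cut. One olefination with a four-carbon phosphonate supplies the whole (2E,4E)-diene ester and leaves a simple aldehyde. The forward step must be E-selective and must tolerate the free C7 hydroxyl. C1 is α to the aldehyde but already holds its preferred configuration.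

**25 to 24 to 23.** Only the oxidation level of the C1 carbon changes (aldehyde, primary alcohol, methyl ester). Going through 24 avoids a partial ester reduction. The demand is oxidation of the primary alcohol of 24 in the presence of the secondary C7 alcohol.

**23 to 21.** A second methoxycarbonyl group is restored at C1. With two identical esters C1 is not a stereocentre and is a good carbon nucleophile, so the C1 configuration need not be controlled during ring formation. The forward dealkoxycarbonylation must end with the ester on the H4a/H8a face. This is the arrangement expected under equilibration (ester equatorial on ring A, trans to C8, butenyl pseudoaxial).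

**21 to 20.** The C7–H bond is cut back to the ketone, which is the parent of the enolate used in the ring closure. Hydride must arrive on the face opposite the C8 methyl group. The reduction is placed before the loss of the ester so that no C7 carbonyl is present in hot DMSO or methoxide.

**20 to 18.** C1–C8a and C8–CH3 are cut. This removes ring A and the stereocentres C8a and C8 in one operation and leaves a monocyclic enone carrying an acyclic malonate. The forward step must close cis, must produce a regiodefined enolate that survives until it is alkylated, and must be complete before the alkylating agent is added.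

**18 to 17.** The C7 carbonyl is masked as a dioxolane. The enone and its γ-hydrogen at C4a are thus protected from every basic and organometallic reagent used earlier. Unmasking must be mild enough not to move any double bond.

**17 to 13.** The C1–C2 bond is cut with transposition of the butenyl double bond, which is a [3,3] shift in the forward sense. This traces the C2 stereocentre and the (E)-butenyl geometry back to one secondary allylic alcohol. The demand is a chair transition state with the carbinol methyl group pseudo-equatorial, an (R)-carbinol and an (E)-alkene.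

**13 to 11 and 12.** The ester C–O bond is cut, giving a dienyl carbinol and a commercial half-ester acid chloride. The acylation must not ionise the dienylic alcohol.

**11 to 8 and 9.** The single bond between the two alkenes of the diene is cut (C3 to the future C2). Both alkene geometries are then fixed separately before the coupling, and the carbinol stereocentre comes from the chiral pool instead of a reduction. The coupling must proceed with retention at both sp2 carbons.

**8 to 7.** The C3=C4 double bond is cut to an aldehyde on C4a and a two-carbon iodo ylide. The olefination must place iodine cis to the ring and must be faster than epimerisation of 7.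

**7 to 6 to 5 to 4.** These are adjustments of oxidation level and protecting groups. The ketalisation must not move the ring double bond into the position next to the stereocentre.

**4 to 1 and 2.** C4a–C5 (Michael bond) and C8=C8a (aldol condensation) are cut, which reduces ring B to two commercial achiral compounds. The C4a stereocentre is set by an amine catalyst. The demand is that the β-silyloxy aldehyde does not eliminate and that 3 does not racemise before it cyclises.

## Other disconnections considered

**Alternative 1:** The cut is C4a–C5 and C8–C8a, so ring B is made by a [4+2] addition. In the forward step 4-(tert-butyldimethylsilyloxy)-2H-thiopyran A1 adds endo to the unsubstituted alkene of 4,4-dimethoxy-2-methylcyclohexa-2,5-dienone A2 under a chiral oxazaborolidinium Lewis acid. The product is the sulfur-bridged adduct A3. Desulfurisation later turns the C5–S–CH2–C8 bridge into C5H2 and the C8 methyl group.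

- In its favour: one catalytic asymmetric step would set C4a, C8a and C8 from two small achiral compounds. The regiochemistry is electronically matched, since the CH2-bearing diene terminus is the nucleophilic one and meets the β-carbon of the dienone.
- Where it is better: the endo bridge fixes the C8 methyl precursor syn to H8a by geometry. The chosen plan relies on the facial selectivity of an enolate alkylation for this. The alternative also reaches the bicyclic core in fewer steps.
- Where it is equal: cis ring fusion is inherent in both.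
- Against it: ring A of A3 has the wrong pattern (ketone at C4, ketal at C1, no substituent at C2). A butenyl cuprate (R2CuLi) would have to add to C2 with facial control next to a ketal. The C4 oxygen would have to be removed with the alkene placed at C3=C4. C1 would have to be homologated with control of its configuration. Raney Ni desulfurisation is only compatible with a substrate that has no other alkene. Quinone monoketals and 2H-thiopyrans are sensitive to strong Lewis acids.
- Comparison: C2 and C1 would be set late by substrate control, whereas the chosen plan sets C2 by chirality transfer from a defined carbinol. The step count saved early would be spent on functional-group changes after the key step, so the total would not be lower.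

**Alternative 2:** The cut is C4a–C5, with a temporary C3–C7 bond. In the forward step the potassium alkoxide (KH, 18-crown-6) of the 2-vinylbicyclo[2.2.2]oct-5-en-2-ol A4 undergoes an anionic oxy-Cope shift to the cis-fused C7 ketone A5.

- In its favour: the reaction type is well established, runs at or below room temperature, and can only give the cis fusion.
- Where it is better: C1 and C2 are fixed on a rigid cage before ring B exists, so no thermodynamic epimerisation at C1 is needed.
- Where it is equal or better: the ring-forming event is concerted and so is not subject to the equilibrium that burdens the chosen key step.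
- Against it: the enolate released is the C6=C7 enolate, and A5 has no C8 methyl group. C8 would have to be methylated later in competition with C6 and with facial control. The chosen plan solves this in the ring-forming step. A4 itself needs a bridgehead methyl group, two defined substituents on one bridge, an enantioselective Diels–Alder reaction of a trisubstituted cyclohexa-1,3-diene that is prone to hydrogen shifts, and a vinyl addition syn to the etheno bridge.
- Comparison: the step count is expected to be higher, and the C8 problem remains open.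

**Alternative 3:** The cut is C4a–C8a and C7–C8. In the forward step the trienyl acetate enal A6 undergoes an intramolecular Diels–Alder reaction, in which the (E)-enal adds across the C4a=C5–C6=C7(OAc) diene. The product is the cis-fused C7 acetate with a C8 formyl group, A7.

- Where it is better: two rings, two bonds and four stereocentres (C4a, C8a, C7, C8) would form in one step, which is more than the chosen key step achieves. C7 arrives at the alcohol oxidation level, so no ketone reduction is needed.
- Where it is equal: the trans relation of C1 and the C8 substituent follows from the enal geometry, as reliably as the anti alkylation of the chosen plan.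
- Against it: A6 is a conjugated triene with a Z central double bond and an enol acetate terminus. It is open to 6π-electrocyclisation, hydrogen shifts and Z/E drift. The face of the diene that is attacked would be controlled only by C1 and C2 in the tether. Afterwards the C8 formyl group must be taken down to methyl in about three steps next to an allylic acetate. The C5=C6 double bond must be saturated in the presence of two trisubstituted alkenes.
- Comparison: the step count after the key step and the assembly of A6 would both exceed those of the chosen plan.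

Key step: step 10

Assumption: the target is taken in the fully protonated form drawn (hydrogen sulfate and free carboxylic acid); this form is liberated only in the last operation, kept cold, and would be stored as its sodium salt.

Remark: the CIP labels at C4a and C8a differ between 19–21 and the later compounds (and at C8a again in 23 and 25) only because the priority of C1 changes; no centre is inverted.

## Route

Step 1
Reactants: 1 3-[tert-butyl(dimethyl)silyl]oxypropanal; 2 but-3-en-2-one
Product: 4 (4S)-4-{[tert-butyl(dimethyl)silyl]oxymethyl}cyclohex-2-en-1-one, via keto aldehyde 3 (not isolated)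
Conditions: (R)-2-[diphenyl(trimethylsilyloxy)methyl]pyrrolidine (10 mol %), ethyl 3,4-dihydroxybenzoate (20 mol %), neat, 4 °C; then Bn2NH·CF3CO2H, PhMe, 45 °C
Reagents that add atoms: none
Why: Enamine Michael addition to the enone followed by amine-salt aldol condensation (organocatalytic Robinson-type annulation); the diaryl(silyloxy)methyl group shields one enamine face, and on the usual model the (R)-catalyst should give (2R)-3 and hence (4S)-4, while the absence of hydroxide keeps the β-silyloxy aldehyde from eliminating.

Step 2
Reactants: 4 (4S)-4-{[tert-butyl(dimethyl)silyl]oxymethyl}cyclohex-2-en-1-one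
Product: 5 tert-butyl{[(8S)-1,4-dioxaspiro[4.5]dec-6-en-8-yl]methoxy}dimethylsilane
Conditions: Me3SiOCH2CH2OSiMe3, Me3SiOTf (cat.), CH2Cl2, −78 °C; pyridine quench
Reagents that add atoms: 1,2-bis(trimethylsilyloxy)ethane, C[Si](C)(C)OCCO[Si](C)(C)C
Why: Noyori ketalisation under aprotic kinetic conditions leaves the double bond where it is, so the stereocentre next to it (the future C4a) is not erased by migration, and the primary silyl ether survives catalytic Me3SiOTf at −78 °C.

Step 3
Reactants: 5 tert-butyl{[(8S)-1,4-dioxaspiro[4.5]dec-6-en-8-yl]methoxy}dimethylsilane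
Product: 6 [(8S)-1,4-dioxaspiro[4.5]dec-6-en-8-yl]methanol
Conditions: Bu4NF, THF, 0 → 23 °C
Reagents that add atoms: none
Why: Fluoride cleavage of the primary silyl ether; the ketal and the allylic stereocentre are inert to Bu4NF.

Step 4
Reactants: 6 [(8S)-1,4-dioxaspiro[4.5]dec-6-en-8-yl]methanol
Product: 7 (8S)-1,4-dioxaspiro[4.5]dec-6-ene-8-carbaldehyde
Conditions: Dess–Martin periodinane, pyridine, CH2Cl2, 0 °C; used crude at once
Reagents that add atoms: none
Why: Dess–Martin oxidation under buffered, non-basic conditions; the β,γ-unsaturated aldehyde can epimerise or move into conjugation, so it is neither chromatographed nor stored.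

Step 5
Reactants: 7 (8S)-1,4-dioxaspiro[4.5]dec-6-ene-8-carbaldehyde
Product: 8 (8S)-8-[(1Z)-2-iodoprop-1-en-1-yl]-1,4-dioxaspiro[4.5]dec-6-ene
Conditions: EtPPh3I, n-BuLi, THF, 23 °C; I2, −78 °C; NaN(SiMe3)2, −20 °C; then 7, −78 → −20 °C
Reagents that add atoms: ethyltriphenylphosphonium iodide, CC[P+](c1ccccc1)(c1ccccc1)c1ccccc1.[I-]; iodine, II
Why: α-Iodo ylide olefination (Stork–Zhao type): kinetically controlled oxaphosphetane formation from the non-stabilised ylide Ph3P=C(I)CH3 should place iodine cis to the ring residue and give the (Z)-2-iodoalkene, and carbonyl addition at −78 °C should be faster than α-deprotonation of 7.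

Step 6
Reactants: 8 (8S)-8-[(1Z)-2-iodoprop-1-en-1-yl]-1,4-dioxaspiro[4.5]dec-6-ene; 9 (2R)-but-3-yn-2-ol
Product: 11 (2R,3E,5Z)-6-[(8S)-1,4-dioxaspiro[4.5]dec-6-en-8-yl]-3,5-dimethylhexa-3,5-dien-2-ol, via alkenylalane 10 (not isolated)
Conditions: 9, AlMe3 (3 equiv), Cp2ZrCl2 (0.3 equiv), CH2Cl2, 0 → 23 °C; volatiles removed; then 8, ZnCl2, Pd(PPh3)4 (5 mol %), THF, 23 → 40 °C; aq. KNaC4H4O6
Reagents that add atoms: trimethylaluminium, C[Al](C)C
Why: Zr-catalysed syn-methylalumination of the alkyne (Negishi carboalumination) gives the (E)-alkenylalane with the new methyl group on the internal carbon, and Al-to-Zn transmetalation with Pd-catalysed alkenyl–alkenyl coupling (Negishi) joins it to 8 with retention at both sp2 carbons; the carbinol centre of 9 is untouched, and free AlMe3 is stripped off before the ketal is exposed.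

Step 7
Reactants: 11 (2R,3E,5Z)-6-[(8S)-1,4-dioxaspiro[4.5]dec-6-en-8-yl]-3,5-dimethylhexa-3,5-dien-2-ol; 12 methyl 3-chloro-3-oxopropanoate
Product: 13 (2R,3E,5Z)-6-[(8S)-1,4-dioxaspiro[4.5]dec-6-en-8-yl]-3,5-dimethylhexa-3,5-dien-2-yl methyl propanedioate
Conditions: pyridine, CH2Cl2, −20 → 0 °C
Reagents that add atoms: none
Why: Acylation of the secondary allylic alcohol with the half-ester acid chloride; low temperature and pyridine suppress ionisation of the dienylic ester.

Step 8
Reactants: 13 (2R,3E,5Z)-6-[(8S)-1,4-dioxaspiro[4.5]dec-6-en-8-yl]-3,5-dimethylhexa-3,5-dien-2-yl methyl propanedioate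
Product: 17 dimethyl 2-[(2E,4R,5Z)-6-[(8S)-1,4-dioxaspiro[4.5]dec-6-en-8-yl]-3,5-dimethylhexa-2,5-dien-4-yl]propanedioate, via silyl ketene acetal 14 (not isolated), via trimethylsilyl ester 15 (not isolated), via malonic half acid 16 (not isolated)
Conditions: LiN(SiMe3)2, Me3SiCl/Et3N, THF, −78 → 65 °C; pH 5 aqueous work-up; crude acid, Me3SiCHN2, PhMe/MeOH, 0 °C
Reagents that add atoms: trimethylsilyldiazomethane, C[Si](C)(C)C=[N+]=[N-]
Why: Ireland–Claisen rearrangement of the malonate silyl ketene acetal: the [3,3] shift through a chair transition state with the carbinol methyl group pseudo-equatorial forms C1–C2 suprafacially, transfers the (R)-carbinol configuration to (R)-C2 and creates the (E)-butenyl double bond; methylation of the liberated acid makes both esters identical, so C1 is not stereogenic.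

Step 9
Reactants: 17 dimethyl 2-[(2E,4R,5Z)-6-[(8S)-1,4-dioxaspiro[4.5]dec-6-en-8-yl]-3,5-dimethylhexa-2,5-dien-4-yl]propanedioate
Product: 18 dimethyl 2-[(2E,4R,5Z)-3,5-dimethyl-6-[(1S)-4-oxocyclohex-2-en-1-yl]hexa-2,5-dien-4-yl]propanedioate
Conditions: pyridinium p-toluenesulfonate, acetone/H2O (10:1), 40 °C
Reagents that add atoms: water, O
Why: Mild acid hydrolysis of the allylic ketal; the weak acid should neither enolise the enone toward C4a nor move the skipped diene, and 18 is used promptly.

Step 10
Reactants: 18 dimethyl 2-[(2E,4R,5Z)-3,5-dimethyl-6-[(1S)-4-oxocyclohex-2-en-1-yl]hexa-2,5-dien-4-yl]propanedioate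
Product: 20 dimethyl (2R,4aR,8R,8aS)-2-[(2E)-but-2-en-2-yl]-3,8-dimethyl-7-oxo-2,4a,5,6,7,8-hexahydronaphthalene-1,1(8aH)-dicarboxylate, via sodium enolate 19 (not isolated)
Conditions: NaH (1.05 equiv), THF, 0 → 23 °C; then MeI (5 equiv), DMPU, −40 → 0 °C
Reagents that add atoms: iodomethane, CI
Why: NaH removes the malonate hydrogen irreversibly (H2 leaves), and the sodium malonate adds to the enone β-carbon C8a; the closest known reaction type is the base-mediated intramolecular Michael addition of malonates to cyclohexenones combined with alkylation of the Michael enolate. Ring A closes in the 6-exo-trig mode. Because the tether is anchored on C4a and held by the (Z)-C3=C4 double bond, C1 can reach C8a only on the face of ring B that carries C4, along the axial trajectory, so the C4a stereocentre sets C8a and the fusion is cis. C2 is not touched, and C1 becomes quaternary with two identical esters and is not stereogenic. Enolate 19 is regiodefined (C7=C8) and has no acidic C–H partner left in the flask, so it should persist until iodomethane is added. Methylation then takes place at C8 on the face anti to the bulky C(CO2Me)2 substituent of C8a, which puts the methyl group trans to C1 and cis to H8a, so C8 is set by C8a. The step needs C- over O-alkylation and a single methylation, which the soft electrophile, the sodium counter-ion with DMPU and the low temperature with excess MeI should secure. It also needs ring closure to be complete before MeI is added, since otherwise the open-chain malonate would be methylated at C1.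

Step 11
Reactants: 20 dimethyl (2R,4aR,8R,8aS)-2-[(2E)-but-2-en-2-yl]-3,8-dimethyl-7-oxo-2,4a,5,6,7,8-hexahydronaphthalene-1,1(8aH)-dicarboxylate
Product: 21 dimethyl (2R,4aR,7S,8R,8aS)-2-[(2E)-but-2-en-2-yl]-7-hydroxy-3,8-dimethyl-2,4a,5,6,7,8-hexahydronaphthalene-1,1(8aH)-dicarboxylate
Conditions: LiBH(s-Bu)3, THF, −78 °C; then NaOH, H2O2, 0 °C
Reagents that add atoms: none
Why: The bulky borohydride avoids the axial trajectory and should add to C7 from the face opposite the C8 methyl group (equatorial attack on the chair with that methyl group equatorial, as in the reduction of 2-methylcyclohexanone to the cis alcohol), giving the (7S) alcohol cis to the methyl group; the esters are not reduced at −78 °C, and the alkoxide cannot lactonise because it is trans-1,3 to C1.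

Step 12
Reactants: 21 dimethyl (2R,4aR,7S,8R,8aS)-2-[(2E)-but-2-en-2-yl]-7-hydroxy-3,8-dimethyl-2,4a,5,6,7,8-hexahydronaphthalene-1,1(8aH)-dicarboxylate
Product: 23 methyl (1S,2R,4aS,7S,8R,8aS)-2-[(2E)-but-2-en-2-yl]-7-hydroxy-3,8-dimethyl-1,2,4a,5,6,7,8,8a-octahydronaphthalene-1-carboxylate, via C1 epimer 22 (not isolated)
Conditions: LiCl, H2O, DMSO, 150 °C; then NaOMe (cat.), MeOH, 50 °C on the crude product
Reagents that add atoms: none
Why: Krapcho dealkoxycarbonylation (chloride attack on a methyl ester, loss of CO2, protonation of the ester enolate) followed by methoxide equilibration, which should converge any (1R) epimer 22 on the (1S) ester that is equatorial on ring A, trans to C8 and cis to the pseudoaxial butenyl group; with C7 already reduced, neither C8 epimerisation nor retro-Michael cleavage is possible.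

Step 13
Reactants: 23 methyl (1S,2R,4aS,7S,8R,8aS)-2-[(2E)-but-2-en-2-yl]-7-hydroxy-3,8-dimethyl-1,2,4a,5,6,7,8,8a-octahydronaphthalene-1-carboxylate
Product: 24 [(1S,2R,4aS,7S,8R,8aR)-2-[(2E)-but-2-en-2-yl]-7-hydroxy-3,8-dimethyl-1,2,4a,5,6,7,8,8a-octahydronaphthalen-1-yl]methanol
Conditions: LiAlH4, THF, 0 °C; H2O, aq. NaOH
Reagents that add atoms: none
Why: Hydride reduction of the ester to the primary alcohol, which fixes the C1 configuration; isolated alkenes are inert.

Step 14
Reactants: 24 [(1S,2R,4aS,7S,8R,8aR)-2-[(2E)-but-2-en-2-yl]-7-hydroxy-3,8-dimethyl-1,2,4a,5,6,7,8,8a-octahydronaphthalen-1-yl]methanol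
Product: 25 (1S,2R,4aS,7S,8R,8aS)-2-[(2E)-but-2-en-2-yl]-7-hydroxy-3,8-dimethyl-1,2,4a,5,6,7,8,8a-octahydronaphthalene-1-carbaldehyde
Conditions: TEMPO (10 mol %), PhI(OAc)2, CH2Cl2, 23 °C
Reagents that add atoms: none
Why: Oxoammonium (TEMPO) oxidation with PhI(OAc)2 is selective for the primary alcohol over the hindered secondary C7 alcohol and stops at the aldehyde; no lactol can form because the two groups are trans-1,3.

Step 15
Reactants: 25 (1S,2R,4aS,7S,8R,8aS)-2-[(2E)-but-2-en-2-yl]-7-hydroxy-3,8-dimethyl-1,2,4a,5,6,7,8,8a-octahydronaphthalene-1-carbaldehyde; 26 ethyl (2E)-4-(diethoxyphosphoryl)but-2-enoate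
Product: 27 ethyl (2E,4E)-5-[(1S,2R,4aS,7S,8R,8aR)-2-[(2E)-but-2-en-2-yl]-7-hydroxy-3,8-dimethyl-1,2,4a,5,6,7,8,8a-octahydronaphthalen-1-yl]penta-2,4-dienoate
Conditions: 26 (2.5 equiv), LiN(SiMe3)2, THF, −78 → 0 °C
Reagents that add atoms: none
Why: Horner–Wadsworth–Emmons olefination with the phosphonocrotonate anion gives the (2E,4E)-dienoate; C1 already holds its preferred configuration, so the basic medium should not degrade it, and the excess anion covers the free hydroxyl.

Step 16
Reactants: 27 ethyl (2E,4E)-5-[(1S,2R,4aS,7S,8R,8aR)-2-[(2E)-but-2-en-2-yl]-7-hydroxy-3,8-dimethyl-1,2,4a,5,6,7,8,8a-octahydronaphthalen-1-yl]penta-2,4-dienoate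
Product: 28 sodium (1S,2R,4aS,7S,8R,8aR)-2-[(2E)-but-2-en-2-yl]-1-[(1E,3E)-5-ethoxy-5-oxopenta-1,3-dien-1-yl]-3,8-dimethyl-1,2,4a,5,6,7,8,8a-octahydronaphthalen-7-yl sulfate
Conditions: SO3·pyridine, pyridine, 45 °C; then aq. NaHCO3
Reagents that add atoms: sulfur trioxide–pyridine complex, O=S(=O)=O.c1ccncc1; sodium hydrogencarbonate, [Na+].OC([O-])=O
Why: O-Sulfation of the only free alcohol with the SO3–pyridine complex; the bicarbonate work-up gives the stable sodium salt.

Step 17
Reactants: 28 sodium (1S,2R,4aS,7S,8R,8aR)-2-[(2E)-but-2-en-2-yl]-1-[(1E,3E)-5-ethoxy-5-oxopenta-1,3-dien-1-yl]-3,8-dimethyl-1,2,4a,5,6,7,8,8a-octahydronaphthalen-7-yl sulfate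
Product: 29 (2E,4E)-5-[(1S,2R,4aS,7S,8R,8aR)-2-[(2E)-but-2-en-2-yl]-3,8-dimethyl-7-(sulfooxy)-1,2,4a,5,6,7,8,8a-octahydronaphthalen-1-yl]penta-2,4-dienoic acid
Conditions: LiOH, THF/MeOH/H2O, 23 °C; then 1 M HCl to pH 2, 0 °C, C18 cartridge
Reagents that add atoms: lithium hydroxide, [Li+].[OH-]
Why: Saponification of the ethyl ester; alkyl sulfate monoanions resist hydroxide at room temperature, and a short cold acidification should give the diacid form drawn.

## Compound list

1 | 3-[tert-butyl(dimethyl)silyl]oxypropanal | CC(C)(C)[Si](C)(C)OCCC=O | starting material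
2 | but-3-en-2-one | CC(=O)C=C | starting material
3 | (2R)-2-{[tert-butyl(dimethyl)silyl]oxymethyl}-5-oxohexanal | O=C[C@@H](CO[Si](C)(C)C(C)(C)C)CCC(C)=O | intermediate
4 | (4S)-4-{[tert-butyl(dimethyl)silyl]oxymethyl}cyclohex-2-en-1-one | O=C1C=C[C@@H](CO[Si](C)(C)C(C)(C)C)CC1 | intermediate
5 | tert-butyl{[(8S)-1,4-dioxaspiro[4.5]dec-6-en-8-yl]methoxy}dimethylsilane | C1COC2(O1)C=C[C@@H](CO[Si](C)(C)C(C)(C)C)CC2 | intermediate
6 | [(8S)-1,4-dioxaspiro[4.5]dec-6-en-8-yl]methanol | C1COC2(O1)C=C[C@@H](CO)CC2 | intermediate
7 | (8S)-1,4-dioxaspiro[4.5]dec-6-ene-8-carbaldehyde | C1COC2(O1)C=C[C@@H](C=O)CC2 | intermediate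
8 | (8S)-8-[(1Z)-2-iodoprop-1-en-1-yl]-1,4-dioxaspiro[4.5]dec-6-ene | C1COC2(O1)C=C[C@@H](/C=C(\I)C)CC2 | intermediate
9 | (2R)-but-3-yn-2-ol | C[C@@H](O)C#C | starting material
10 | dimethylaluminium (2R,3E)-4-(dimethylalumanyl)-3-methylbut-3-en-2-olate (alkenylalane) | C[C@@H](O[Al](C)C)/C(C)=C/[Al](C)C | intermediate
11 | (2R,3E,5Z)-6-[(8S)-1,4-dioxaspiro[4.5]dec-6-en-8-yl]-3,5-dimethylhexa-3,5-dien-2-ol | C1COC2(O1)C=C[C@@H](/C=C(C)\C=C(/C)[C@@H](C)O)CC2 | intermediate
12 | methyl 3-chloro-3-oxopropanoate | COC(=O)CC(Cl)=O | starting material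
13 | (2R,3E,5Z)-6-[(8S)-1,4-dioxaspiro[4.5]dec-6-en-8-yl]-3,5-dimethylhexa-3,5-dien-2-yl methyl propanedioate | C1COC2(O1)C=C[C@@H](/C=C(C)\C=C(/C)[C@@H](C)OC(=O)CC(=O)OC)CC2 | intermediate
14 | trimethylsilyl ketene acetal of 13 (silylated on the carbonyl oxygen of the dienyl ester) | C1COC2(O1)C=C[C@@H](/C=C(C)\C=C(/C)[C@@H](C)OC(O[Si](C)(C)C)=CC(=O)OC)CC2 | intermediate
15 | methyl trimethylsilyl 2-[(2E,4R,5Z)-6-[(8S)-1,4-dioxaspiro[4.5]dec-6-en-8-yl]-3,5-dimethylhexa-2,5-dien-4-yl]propanedioate (both configurations at the malonate carbon) | C/C=C(\C)[C@@H](C(C(=O)O[Si](C)(C)C)C(=O)OC)/C(C)=C\[C@H]1CCC2(OCCO2)C=C1 | intermediate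
16 | 2-[(2E,4R,5Z)-6-[(8S)-1,4-dioxaspiro[4.5]dec-6-en-8-yl]-3,5-dimethylhexa-2,5-dien-4-yl]-3-methoxy-3-oxopropanoic acid (both configurations at the malonate carbon) | C/C=C(\C)[C@@H](C(C(=O)O)C(=O)OC)/C(C)=C\[C@H]1CCC2(OCCO2)C=C1 | intermediate
17 | dimethyl 2-[(2E,4R,5Z)-6-[(8S)-1,4-dioxaspiro[4.5]dec-6-en-8-yl]-3,5-dimethylhexa-2,5-dien-4-yl]propanedioate | C/C=C(\C)[C@@H](C(C(=O)OC)C(=O)OC)/C(C)=C\[C@H]1CCC2(OCCO2)C=C1 | intermediate
18 | dimethyl 2-[(2E,4R,5Z)-3,5-dimethyl-6-[(1S)-4-oxocyclohex-2-en-1-yl]hexa-2,5-dien-4-yl]propanedioate | C/C=C(\C)[C@@H](C(C(=O)OC)C(=O)OC)/C(C)=C\[C@H]1CCC(=O)C=C1 | intermediate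
19 | sodium (2R,4aR,8aS)-2-[(2E)-but-2-en-2-yl]-1,1-bis(methoxycarbonyl)-3-methyl-1,2,4a,5,6,8a-hexahydronaphthalen-7-olate (C7=C8 enolate) | C/C=C(\C)[C@@H]1C(C)=C[C@H]2CCC([O-])=C[C@H]2C1(C(=O)OC)C(=O)OC.[Na+] | intermediate
20 | dimethyl (2R,4aR,8R,8aS)-2-[(2E)-but-2-en-2-yl]-3,8-dimethyl-7-oxo-2,4a,5,6,7,8-hexahydronaphthalene-1,1(8aH)-dicarboxylate | C/C=C(\C)[C@@H]1C(C)=C[C@H]2CCC(=O)[C@H](C)[C@H]2C1(C(=O)OC)C(=O)OC | intermediate
21 | dimethyl (2R,4aR,7S,8R,8aS)-2-[(2E)-but-2-en-2-yl]-7-hydroxy-3,8-dimethyl-2,4a,5,6,7,8-hexahydronaphthalene-1,1(8aH)-dicarboxylate | C/C=C(\C)[C@@H]1C(C)=C[C@H]2CC[C@H](O)[C@H](C)[C@H]2C1(C(=O)OC)C(=O)OC | intermediate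
22 | methyl (1R,2R,4aS,7S,8R,8aS)-2-[(2E)-but-2-en-2-yl]-7-hydroxy-3,8-dimethyl-1,2,4a,5,6,7,8,8a-octahydronaphthalene-1-carboxylate | C/C=C(\C)[C@@H]1C(C)=C[C@H]2CC[C@H](O)[C@H](C)[C@H]2[C@H]1C(=O)OC | intermediate
23 | methyl (1S,2R,4aS,7S,8R,8aS)-2-[(2E)-but-2-en-2-yl]-7-hydroxy-3,8-dimethyl-1,2,4a,5,6,7,8,8a-octahydronaphthalene-1-carboxylate | C/C=C(\C)[C@@H]1C(C)=C[C@H]2CC[C@H](O)[C@H](C)[C@H]2[C@@H]1C(=O)OC | intermediate
24 | [(1S,2R,4aS,7S,8R,8aR)-2-[(2E)-but-2-en-2-yl]-7-hydroxy-3,8-dimethyl-1,2,4a,5,6,7,8,8a-octahydronaphthalen-1-yl]methanol | C/C=C(\C)[C@@H]1C(C)=C[C@H]2CC[C@H](O)[C@H](C)[C@H]2[C@@H]1CO | intermediate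
25 | (1S,2R,4aS,7S,8R,8aS)-2-[(2E)-but-2-en-2-yl]-7-hydroxy-3,8-dimethyl-1,2,4a,5,6,7,8,8a-octahydronaphthalene-1-carbaldehyde | C/C=C(\C)[C@@H]1C(C)=C[C@H]2CC[C@H](O)[C@H](C)[C@H]2[C@@H]1C=O | intermediate
26 | ethyl (2E)-4-(diethoxyphosphoryl)but-2-enoate | CCOC(=O)/C=C/CP(=O)(OCC)OCC | starting material
27 | ethyl (2E,4E)-5-[(1S,2R,4aS,7S,8R,8aR)-2-[(2E)-but-2-en-2-yl]-7-hydroxy-3,8-dimethyl-1,2,4a,5,6,7,8,8a-octahydronaphthalen-1-yl]penta-2,4-dienoate | C/C=C(\C)[C@@H]1C(C)=C[C@H]2CC[C@H](O)[C@H](C)[C@H]2[C@@H]1/C=C/C=C/C(=O)OCC | intermediate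
28 | sodium (1S,2R,4aS,7S,8R,8aR)-2-[(2E)-but-2-en-2-yl]-1-[(1E,3E)-5-ethoxy-5-oxopenta-1,3-dien-1-yl]-3,8-dimethyl-1,2,4a,5,6,7,8,8a-octahydronaphthalen-7-yl sulfate | C/C=C(\C)[C@@H]1C(C)=C[C@H]2CC[C@H](OS(=O)(=O)[O-])[C@H](C)[C@H]2[C@@H]1/C=C/C=C/C(=O)OCC.[Na+] | intermediate
29 | (2E,4E)-5-[(1S,2R,4aS,7S,8R,8aR)-2-[(2E)-but-2-en-2-yl]-3,8-dimethyl-7-(sulfooxy)-1,2,4a,5,6,7,8,8a-octahydronaphthalen-1-yl]penta-2,4-dienoic acid | C/C=C(\C)[C@@H]1C(C)=C[C@H]2CC[C@H](OS(=O)(=O)O)[C@H](C)[C@H]2[C@@H]1/C=C/C=C/C(=O)O | target

## Step count and least certain steps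

Total step count: 17. Longest linear sequence: 17 steps (1 and 2 to 29); 9, 12 and 26 are commercial and enter at steps 6, 7 and 15.

**Step 10 (key step).** The ring closure is an equilibrium between a stabilised malonate anion and a less stabilised ketone enolate beside a new quaternary carbon. If it stops short of completion, iodomethane alkylates C1 of the open-chain malonate. Proton exchange between enolate and product can cause a second methylation or loss of regiocontrol. The malonate anion may also abstract the γ-hydrogen at C4a and erode that centre. The fallback sets out from 18 and returns at 20. After the NaH ring closure the enolate is intercepted at −78 °C with Me3SiCl/Et3N. This should drain the equilibrium, because the ketone enolate is silylated much faster than the malonate anion, and gives the trimethylsilyl enol ether F1. Et2Zn/CH2I2 should cyclopropanate this electron-rich double bond in preference to the two trisubstituted alkenes, on the face anti to C1, to give the siloxycyclopropane F2. K2CO3 in MeOH then opens the C7–CH2 bond and delivers 20 with the C8 methyl group in place. No free enolate meets an alkylating agent in this sequence.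

**Step 1.** Silanolate may be lost by β-elimination from the enamine of 1 or from 3 during the aldol condensation. Slow cyclisation of 3 may allow its α-centre to racemise. The fallback sets out from commercial 4-(hydroxymethyl)cyclohexan-1-one F3 and returns at 4. Silylation (t-BuMe2SiCl, imidazole) gives the ketone F4. Enantiotopic deprotonation with the appropriate enantiomer of LiN(CHMePh)2 in the presence of LiCl and Me3SiCl gives the (S)-configured trimethylsilyl enol ether F5. Saegusa–Ito oxidation with Pd(OAc)2 gives 4.

**Step 5.** The basic ylide may deprotonate 7 at the doubly activated α-position, causing epimerisation or conjugation. The Z selectivity and conversion of this olefination are also moderate. The fallback sets out from 7 and returns at 11, and it bypasses step 6 as well.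
- (CF3CH2O)2P(O)CH(CH3)CO2Me with KN(SiMe3)2 and 18-crown-6 at −78 °C gives the (Z)-enoate F6.
- (i-Bu)2AlH gives the (Z)-allylic alcohol F7.
- MnO2 gives the (Z)-enal F8.
- Ph3P=C(CH3)C(O)CH3 gives the (3E,5Z)-dienone F9.
- (S)-2-Methyl-CBS-oxazaborolidine with BH3·SMe2 reduces F9 to the (R)-carbinol 11.

**Step 6.** Carboalumination of the free propargylic alcohol may be incomplete. Residual alane may attack the allylic ketal. The coupling of two hindered alkenyl partners may be slow enough for the iodide to isomerise. The fallback sets out from 8 and 9 and returns at 11. The same carboalumination of 9, quenched with I2, gives (2R,3E)-4-iodo-3-methylbut-3-en-2-ol F10. Miyaura borylation of 8 (B2pin2, PdCl2(dppf), KOPh) gives the alkenyl pinacol boronate F11 with boron cis to the ring. Suzuki–Miyaura coupling of F11 with F10 (Pd(PPh3)4, aq. K3PO4) gives 11 without any aluminium reagent near the ketal.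

**Step 11.** Facial selectivity may be poor if 20 reacts through the chair in which the C8 methyl group is axial and the geminal esters cover the top face of C7. The fallback sets out from 20 and returns at 23. The order of the two steps is reversed. LiCl/H2O/DMSO and then NaOMe give the keto monoester F12. Reduction of F12 with LiBH(s-Bu)3 then meets only H1 on the top face at C1 and should give 23 directly.

## Further compounds

F1 | step 10 | dimethyl (2R,4aR,8aS)-2-[(2E)-but-2-en-2-yl]-3-methyl-7-(trimethylsilyloxy)-2,4a,5,6-tetrahydronaphthalene-1,1(8aH)-dicarboxylate | C/C=C(\C)[C@@H]1C(C)=C[C@H]2CCC(O[Si](C)(C)C)=C[C@H]2C1(C(=O)OC)C(=O)OC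
F2 | step 10 | siloxycyclopropane from F1: CH2 bridging C7 and C8 on the face of H8a, Me3SiO on C7 on the opposite face, other centres as in 20 | C/C=C(\C)[C@@H]1C(C)=C[C@H]2CC[C@]3(O[Si](C)(C)C)C[C@@H]3[C@H]2C1(C(=O)OC)C(=O)OC
F3 | step 1 | 4-(hydroxymethyl)cyclohexan-1-one | O=C1CCC(CO)CC1
F4 | step 1 | 4-{[tert-butyl(dimethyl)silyl]oxymethyl}cyclohexan-1-one | O=C1CCC(CO[Si](C)(C)C(C)(C)C)CC1
F5 | step 1 | tert-butyl(dimethyl){[(1S)-4-(trimethylsilyloxy)cyclohex-3-en-1-yl]methoxy}silane | C[Si](C)(C)OC1=CC[C@@H](CO[Si](C)(C)C(C)(C)C)CC1
F6 | step 5 | methyl (2Z)-3-[(8S)-1,4-dioxaspiro[4.5]dec-6-en-8-yl]-2-methylprop-2-enoate | C1COC2(O1)C=C[C@@H](/C=C(C)\C(=O)OC)CC2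
F7 | step 5 | (2Z)-3-[(8S)-1,4-dioxaspiro[4.5]dec-6-en-8-yl]-2-methylprop-2-en-1-ol | C1COC2(O1)C=C[C@@H](/C=C(C)\CO)CC2
F8 | step 5 | (2Z)-3-[(8S)-1,4-dioxaspiro[4.5]dec-6-en-8-yl]-2-methylprop-2-enal | C1COC2(O1)C=C[C@@H](/C=C(C)\C=O)CC2
F9 | step 5 | (3E,5Z)-6-[(8S)-1,4-dioxaspiro[4.5]dec-6-en-8-yl]-3,5-dimethylhexa-3,5-dien-2-one | C1COC2(O1)C=C[C@@H](/C=C(C)\C=C(/C)C(C)=O)CC2
F10 | step 6 | (2R,3E)-4-iodo-3-methylbut-3-en-2-ol | C[C@@H](O)/C(C)=C/I
F11 | step 6 | (8S)-8-[2-(4,4,5,5-tetramethyl-1,3,2-dioxaborolan-2-yl)prop-1-en-1-yl]-1,4-dioxaspiro[4.5]dec-6-ene, boron cis to the ring | C1COC2(O1)C=C[C@@H](/C=C(\B1OC(C)(C)C(C)(C)O1)C)CC2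
F12 | step 11 | methyl (1S,2R,4aS,8R,8aS)-2-[(2E)-but-2-en-2-yl]-3,8-dimethyl-7-oxo-1,2,4a,5,6,7,8,8a-octahydronaphthalene-1-carboxylate | C/C=C(\C)[C@@H]1C(C)=C[C@H]2CCC(=O)[C@H](C)[C@H]2[C@@H]1C(=O)OC
A1 | alternative 1 | 4-(tert-butyldimethylsilyloxy)-2H-thiopyran | C1SC=CC(O[Si](C)(C)C(C)(C)C)=C1
A2 | alternative 1 | 4,4-dimethoxy-2-methylcyclohexa-2,5-dien-1-one | COC1(OC)C=CC(=O)C(C)=C1
A3 | alternative 1 | endo sulfur-bridged cis-fused Diels–Alder adduct of A1 and A2 | C1=C(C)C(=O)[C@H]2[C@H]3C=C(O[Si](C)(C)C(C)(C)C)[C@H](CS3)[C@H]2C1(OC)OC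
A4 | alternative 2 | 2-vinylbicyclo[2.2.2]oct-5-en-2-ol with bridgeheads C3 (methyl) and C8a, butenyl on C2 and silyloxymethyl on C1, vinyl syn to the etheno bridge | C/C=C(\C)[C@@H]1[C@]2(C)C=C[C@@H](C[C@@]2(O)C=C)[C@@H]1CO[Si](C)(C)C(C)(C)C
A5 | alternative 2 | cis-fused C7 ketone from the oxy-Cope shift of A4 | C/C=C(\C)[C@@H]1C(C)=C[C@H]2CCC(=O)C[C@H]2[C@@H]1CO[Si](C)(C)C(C)(C)C
A6 | alternative 3 | trienyl acetate enal: (E)-enal tethered through C1 and C2 to a (3Z,4aZ,6E)-triene ending in the enol acetate | C/C=C(\C)[C@@H]([C@@H](CO[Si](C)(C)C(C)(C)C)/C=C/C=O)/C(C)=C\C=C/C=C/OC(C)=O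
A7 | alternative 3 | cis-fused C7 acetate with C8 formyl group and C5=C6 double bond | C/C=C(\C)[C@@H]1C(C)=C[C@H]2C=C[C@H](OC(C)=O)[C@H](C=O)[C@H]2[C@@H]1CO[Si](C)(C)C(C)(C)C
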